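**Remarks.** Cembrane numbering is used for every compound: ring carbons C1–C14, C15 the lactone α-carbon, C16 the lactone carbonyl, C17 the methyl on C15, C18 the methyl on C4, C19 the methylene on C8, C20 the methyl on C12. C1, C2 and C3 of geraniol become C2, C3 and C4. Assumption: the L-fructose-derived enantiomer of the Shi ketone (made from L-sorbose) is taken as available.

## Analysis of the target

CNP0262409.1 is a cembranolide: a 14-membered carbocycle (C1–C14) bridged between C1 and C3 by a δ-lactone (O–C3–C2–C1–C15–C16). It carries a trisubstituted oxirane at C11–C12, a tertiary carbinol at C4 and a secondary allylic carbinol at C7 next to the exocyclic C8=C19 methylene. The seven stereocentres are 1R, 3R, 4S, 7R, 11S, 12S and 15S. In the lactone chair the C4 branch on C3, the C14 branch on C1 and the C17 methyl on C15 are all equatorial (C1/C3 cis, C1/C15 trans), so C15 is the stable epimer. The C3/C4 pair has the relation that anti addition of two oxygens to an E alkene would give; C7 and the trans epoxide are remote from this cluster and from each other. Sensitive points are the epoxide (acid, transannular hydroxyls), the 2-methylene allylic alcohol, the base-labile lactone, and the γ-relation of O4 to C7, which turns a C7 aldehyde into a lactol unless O4 is blocked. The hard part is C1, a stereocentre with three carbon branches and no heteroatom, inside a ring that must still be closed. The strategy rests on two facts: C16 has one carbon neighbour (C15) and sits between O3 and C15, and C1 carries two two-carbon arms, C15–C17 and C14–C13. A C1 with two vinyl groups is therefore prochiral, and C16 can enter as carbon monoxide at one of them.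

## Retrosynthetic reasoning

**27 to 25.** Removal of the O4 silyl group leads back to 26, and the oxirane of 26 is cut to the E-C11=C12 alkene of 25. No hydroxyl is close enough to direct this epoxidation, so it is reagent-controlled, and it is placed last to keep the epoxide away from organometallic and Lewis-acidic steps. The forward reaction has to prefer the trisubstituted alkene over the C8 methylene and override any facial bias of the ring.

**25 to 22.** C7 is far from every other centre, so it is taken from a catalyst: 25 comes from enone 24 by enantioselective carbonyl reduction, and 24 from the C7-epimeric alcohol 23. The ring is opened at C7–C8, between the carbinol carbon and the sp2 carbon C8, giving bromo aldehyde 22. An alkenylchromium addition forms this bond in the presence of the lactone, and because C7 is corrected afterwards the stereochemical outcome of the ring closure does not matter.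

**22 to 14 and 19.** Aldehyde 22 is the oxidised form of the primary silyl ether 21, which is cut at C12–C13 into lactone 14 and the C8–C12 arm 19 (hydroboration of the C13=C14 vinyl group, then B-alkyl Suzuki coupling). The order of the two unions follows from chemoselectivity. A hindered dialkylborane adds to a 2-substituted terminal alkene such as C8=C19 no more slowly than to a vinyl group, so hydroboration is done while the vinyl group of 14 is the only alkene. An arm with halides at both C8 and C12 can be addressed selectively by palladium (iodide before bromide) but not by chromium/nickel in the opposite sense. C12–C13 is therefore made first, between two molecules, and C7–C8 closes the ring.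

**14 to 12.** This is the disconnection that carries the strategy. Cutting C15–C16 and C16–O3 removes the carbonyl carbon and turns the C15–C17 arm into a second vinyl group, so the precursor is divinyl alcohol 12, in which C1 is not a stereocentre. Other cuts (conjugate addition to an unsaturated lactone, enolate alkylation, sigmatropic rearrangement) would all have to create C1 without help from C3. The forward reaction must carbonylate one vinyl group at its inner carbon, let O3 capture the acyl group, and choose between the two diastereotopic vinyl groups under the influence of C3. C15 can be left to equilibration because the wanted epimer is the stable one. The C7 oxygen is carried as a primary triethylsilyl ether and O4 as a tertiary one, because the primary ether can later be oxidised off without touching the tertiary one; a bulky arylsilyl ether at C7 could not be removed selectively.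

**12 to 9 and 10.** 12 is cut at C1–C2. The pentadienyl anion 11 from 10 brings C1 with both vinyl groups in one piece, and the terminal epoxide 9 already holds the C3 oxygen; opening at the CH2 end cannot touch C3. O4 must be silylated here, since a free tertiary alkoxide next to the epoxide would rearrange.

**9 to 6.** The C7 silyl ether of 9 comes from alcohol 8, made by ozonolysis and reduction of the prenyl end of 7, the silyl ether of epoxy alcohol 6. The prenyl group is a masked C7 carbonyl that survives the earlier steps.

**6 to 1.** The C3/C4 pair is traced to the Sharpless epoxide 2 of geraniol (1) with inversion at C3. A Payne rearrangement achieves this, since it can move the epoxide only by back-side attack at C3; hydrolytic trapping then gives triol 4. A Lewis-acid neighbouring-group opening was not used, because attack at the tertiary C4 would compete and lead to the enantiomeric triol. The terminal epoxide (as alkoxide 3) cannot be isolated from the Payne equilibrium, so it is re-made from 4 through sulfonate 5 under non-equilibrating conditions.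

**19 to 15.** The arm is cut at the 2-bromoalkene (bromoboration of alkyne 18), at C8–C9 (acetylide alkylation of sulfonate 17) and at the C12–I bond (hydrozirconation–iodination of 15 to 16). This fixes the E geometry of the later C11=C12 alkene on a five-carbon molecule.

## Alternatives that were turned down

**Alternative 1:** pinacol macrocyclisation across C3–C4.
- Disconnection: the bond between the two carbinol carbons, in a ring whose lactone is not yet closed (C16 as a silylated primary alcohol).
- Forward key step: low-valent titanium from TiCl3(DME)1.5 and Zn(Cu) would couple the C3 aldehyde and the C4 methyl ketone of seco keto aldehyde A1 to the macrocyclic 3,4-diol A2, making the ring, C3–C4 and both carbinol centres at once.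
- For: it is the most convergent option, and ketyl couplings close 14-membered terpenoid rings well. On ring-closure economy it is stronger than the route chosen here, which spends three steps at C7–C8.
- Against: C3 and C4 would be set only by the conformation of a flexible 14-membered transition state, with four diastereomers possible and nothing in A1 close enough to bias the outcome. Deoxygenation of the titanium pinacolate to the alkene has to be stopped. The lactone cannot be present, so after A2 the C16 oxygen must be freed, oxidised to the acid level beside a free 1,2-diol and closed onto O3 rather than O4. C1 and C15 must be made beforehand in an open chain.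
- Comparison: the chosen strategy sets C3/C4 at the start by a reagent-controlled epoxidation with a defined inversion and then uses C3 to control C1 and C15.

**Alternative 2:** biomimetic bis-epoxidation and lactonisation.
- Disconnection: the oxirane, the C4–O bond and the O3–C3 bond are traced to two E alkenes and a free C16 acid.
- Forward key step: KHSO5 with the L-series fructose-derived ketone would epoxidise both E-trisubstituted alkenes of the macrocyclic diene acid A3; the carboxylate would then open the 3,4-epoxide at C3 (6-exo, inversion) to give A4, the C7 triethylsilyl ether of the target.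
- For: four C–O bonds and four stereocentres in one operation, no protecting group on O4, and a shorter endgame than the one proposed here. In step economy after ring formation it is clearly stronger.
- Against: A3 holds C1, C15 and C7 as isolated stereocentres in a ring with two E-trisubstituted alkenes, so the difficult part is moved into the precursor and not solved. Both epoxidations must follow the catalyst on a macrocycle that has its own facial preference, and one mismatch gives a diastereomer that cannot be corrected. The carboxylate must attack the secondary C3 and not the tertiary C4, which is the carbon favoured under the acid catalysis such an opening needs, and that acid also threatens the 11,12-epoxide.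
- Comparison: in the chosen route the lactone regiochemistry is fixed by the ring size of acyl capture and C3/C4 are in place before C1 forms; the price is a longer endgame.

**Alternative 3:** sulfone carbanion ring closure at C9–C10.
- Disconnection: the bond between the two allylic positions C9 and C10.
- Forward key step: KN(SiMe3)2 would deprotonate the C10 allylic phenyl sulfone of the open-chain sulfone bromide A5, and the carbanion would displace the C9 allylic bromide to give the macrocyclic sulfone A6 as C10 epimers; the sulfonyl group is removed reductively later.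
- For: sulfone alkylation is among the most dependable cembrane ring closures, it is irreversible and leaves no permanent stereocentre. As a ring closure it is at least as strong as the chromium-mediated one used here, which needs two further steps to fix C7.
- Against: the lactone of A5 is exposed to a strong amide base and to the carbanion (acyl attack, enolate alkylation by the bromide). The 2-substituted allylic bromide can react in the SN2′ sense. Reductive desulfonylation of an allylic sulfone risks alkene migration and costs at least two extra steps. Above all it is only a ring closure: A5 already contains the lactone with C1 and C15, and their origin is left open.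
- Comparison: the chosen strategy answers exactly that open question, with one carbonylation from a non-stereogenic C1.

Key step: step 8

## Route

Step 1
Reactants: 1 geraniol
Product: 2 (2S,3S)-2,3-epoxygeraniol
Conditions: Ti(OiPr)4 (5 mol %), L-(+)-diethyl tartrate (6 mol %), t-BuOOH, 4 Å MS, CH2Cl2, −20 °C
Reagents that add atoms: tert-butyl hydroperoxide, CC(C)(C)OO
Why: Sharpless asymmetric epoxidation; the L-(+)-tartrate catalyst delivers oxygen to the face of the E allylic alcohol that gives the (2S,3S)-epoxide, which fixes C4 (S) and its oxygen. The remote trisubstituted alkene has no directing hydroxyl and is left alone.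

Step 2
Reactants: 2 (2S,3S)-2,3-epoxygeraniol
Product: 4 (2R,3S)-3,7-dimethyloct-6-ene-1,2,3-triol, via Payne alkoxide 3 (not isolated)
Conditions: NaOH (0.5 M), t-BuOH/H2O, 75 °C
Reagents that add atoms: water, O
Why: Payne rearrangement with hydrolytic trapping: the primary alkoxide displaces the epoxide oxygen at the secondary carbon with inversion, and hydroxide opens the terminal epoxide of 3 at its CH2. Direct hydroxide attack on 2 at the same secondary carbon gives the same triol and the tertiary carbon is not open to SN2 attack, so every base pathway should converge on the C3-inverted triol (C3 R, C4 S).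

Step 3
Reactants: 4 (2R,3S)-3,7-dimethyloct-6-ene-1,2,3-triol
Product: 6 epoxy alcohol (2S)-6-methyl-2-[(2R)-oxiran-2-yl]hept-5-en-2-ol, via primary tosylate 5 (not isolated)
Conditions: TsCl, Et3N, Bu2SnO (2 mol %), CH2Cl2, 0 °C → rt; then K2CO3, MeOH, 0 °C
Reagents that add atoms: none
Why: Tin-catalysed sulfonylation picks the primary hydroxyl of the 1,2-diol, and the secondary alkoxide then closes the oxirane by 3-exo-tet displacement at C2, so C3 keeps its configuration. At 0 °C without hydroxide the reverse Payne equilibration to 2 should be slow.

Step 4
Reactants: 6 epoxy alcohol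
Product: 7 triethyl{[(2S)-6-methyl-2-[(2R)-oxiran-2-yl]hept-5-en-2-yl]oxy}silane
Conditions: Et3SiOTf, 2,6-lutidine, CH2Cl2, −78 °C
Reagents that add atoms: triethylsilyl trifluoromethanesulfonate, CC[Si](CC)(CC)OS(=O)(=O)C(F)(F)F
Why: Silyl triflate with a hindered pyridine base silylates the tertiary alcohol at −78 °C, faster than it can open the epoxide. The ether blocks Payne rearrangement in step 7 and lactol formation later.

Step 5
Reactants: 7 epoxide C4 triethylsilyl ether
Product: 8 (4S)-4-[(2R)-oxiran-2-yl]-4-[(triethylsilyl)oxy]pentan-1-ol
Conditions: O3, CH2Cl2/MeOH, −78 °C; then NaBH4, −78 → 0 °C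
Reagents that add atoms: ozone, [O-][O+]=O
Why: Ozonolysis of the only alkene with reductive borohydride work-up gives the primary C7 alcohol; the epoxide and the tertiary silyl ether are inert to both reagents.

Step 6
Reactants: 8 primary alcohol
Product: 9 (2R)-2-{(2S)-2,5-bis[(triethylsilyl)oxy]pentan-2-yl}oxirane
Conditions: Et3SiCl, imidazole, CH2Cl2, 0 °C
Reagents that add atoms: chlorotriethylsilane, CC[Si](Cl)(CC)CC
Why: Standard silylation under neutral conditions that spare the epoxide. A primary triethylsilyl ether is chosen because it can later be oxidised directly to the aldehyde beside the tertiary one.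

Step 7
Reactants: 9 bis-silylated epoxide; 10 penta-1,4-diene
Product: 12 divinyl alcohol (5R,6S)-3-ethenyl-6-methyl-6,9-bis[(triethylsilyl)oxy]non-1-en-5-ol, via pentadienyllithium 11 (not isolated)
Conditions: 10, n-BuLi, THF, −78 → 0 °C; then 9, −78 → −20 °C; NH4Cl (aq) at −20 °C
Reagents that add atoms: none
Why: Epoxide opening by an organolithium: pentadienyllithium attacks the CH2 end of the monosubstituted epoxide, mainly through its central carbon, which carries the highest charge density, to give the 3-substituted penta-1,4-diene. C3 is not touched and C1 is not yet a stereocentre; the cold quench is meant to prevent a 1,2-shift of the silyl group to the new alkoxide.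

Step 8
Reactants: 12 divinyl alcohol
Product: 14 vinyl lactone (3S,4S,6R)-4-ethenyl-3-methyl-6-{(2S)-2,5-bis[(triethylsilyl)oxy]pentan-2-yl}oxan-2-one, via C15-epimeric lactone mixture 13 (not isolated)
Conditions: Pd(OAc)2 (5 mol %), dppb (10 mol %), CO (60 bar), H2 (5 bar), CH2Cl2, 100 °C; then DBU, toluene, 80 °C
Reagents that add atoms: carbon monoxide, [C-]#[O+]
Why: Proposed new method: Pd(OAc)2, 1,4-bis(diphenylphosphino)butane, CO and H2 should give a divalent palladium hydride that adds reversibly and in the Markovnikov sense to either vinyl group, placing palladium on C15; CO inserts, and the C3 hydroxyl takes the acyl carbon (6-exo-trig) to close the δ-lactone and return the hydride. The closest known reaction is the palladium/diphosphine cyclocarbonylation of allylic and homoallylic alcohols and of 2-allylphenols to α-methyl lactones; selection between two diastereotopic vinyl groups of a skipped-diene carbinol has not been shown. Branched regiochemistry follows from ring size, since the linear acyl could only close a seven-membered ring and should revert. C1 is set at ring closure: the two diastereomeric acyl complexes interconvert through β-hydride elimination toward C17 and re-addition, and the one whose chair holds both the bulky C4 branch on C3 and the spectator vinyl on C1 equatorial should lactonise faster, giving the 1,3-cis lactone (1S in 14 by the sequence rule, the arrangement that is 1R in 27). C15 is set by the same chair (equatorial methyl) and, for what escapes it, by DBU equilibration through the lactone enolate to the all-equatorial 15S epimer. The step needs group selectivity, Markovnikov regiochemistry and suppression of β-hydride elimination toward C1, which would conjugate the skipped diene; the chelating diphosphine and high CO pressure serve the last, and the silyl ether on O4 removes the only competing nucleophile.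

Step 9
Reactants: 15 pent-3-yn-1-ol
Product: 16 (3E)-4-iodopent-3-en-1-ol
Conditions: Cp2Zr(H)Cl (2.5 equiv), THF, rt; then I2, 0 °C
Reagents that add atoms: iodine, II
Why: Hydrozirconation–iodination: syn addition of Zr–H places zirconium on the methyl-bearing alkyne carbon after equilibration with excess reagent, and iodinolysis with retention gives the E 2-iodoalkene (iodine trans to the chain). The first equivalent of hydride is consumed by the hydroxyl.

Step 10
Reactants: 16 (3E)-4-iodopent-3-en-1-ol
Product: 17 (3E)-4-iodopent-3-en-1-yl 4-methylbenzenesulfonate
Conditions: TsCl, Et3N, DMAP (cat.), CH2Cl2, 0 °C → rt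
Reagents that add atoms: 4-methylbenzenesulfonyl chloride, Cc1ccc(cc1)S(=O)(=O)Cl
Why: Standard sulfonylation of a primary alcohol; the vinyl iodide is inert.

Step 11
Reactants: 17 tosylate
Product: 18 (5E)-6-iodohept-5-en-1-yne
Conditions: LiC≡CH·H2NCH2CH2NH2, DMSO, 15 °C → rt
Reagents that add atoms: lithium acetylide (ethylenediamine complex), [Li+].[C-]#C
Why: SN2 alkylation of an acetylide by a primary sulfonate in a dipolar aprotic solvent forms C8–C9. The trisubstituted vinyl iodide has no anti hydrogen for elimination and does not react with the acetylide.

Step 12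
Reactants: 18 (5E)-6-iodohept-5-en-1-yne
Product: 19 (2E)-6-bromo-2-iodohepta-2,6-diene
Conditions: B-Br-9-BBN, CH2Cl2, 0 °C; then AcOH, 0 °C → rt
Reagents that add atoms: B-bromo-9-borabicyclo[3.3.1]nonane, BrB1C2CCCC1CCC2
Why: Haloboration: the bromoborane adds cis across terminal alkynes only, with bromine on the internal carbon, and protonolysis of the vinyl–boron bond with acetic acid leaves the 2-bromo-1-alkene.

Step 13
Reactants: 14 vinyl lactone; 19 (2E)-6-bromo-2-iodohepta-2,6-diene
Product: 21 bromodiene lactone (3S,4R,6R)-4-[(3E)-7-bromo-3-methylocta-3,7-dien-1-yl]-3-methyl-6-{(2S)-2,5-bis[(triethylsilyl)oxy]pentan-2-yl}oxan-2-one, via B-alkyl-9-BBN adduct 20 (not isolated)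
Conditions: 9-BBN-H, THF, 0 °C → rt; H2O; then 19, Pd(dppf)Cl2 (5 mol %), AsPh3, Cs2CO3, DMF/H2O, rt
Reagents that add atoms: none
Why: B-alkyl Suzuki–Miyaura coupling: the borane adds anti-Markovnikov to the only alkene of 14, and at room temperature zerovalent palladium inserts into the vinyl iodide and leaves the vinyl bromide. The E geometry of 19 is retained, which fixes the C11=C12 alkene and forms C12–C13.

Step 14
Reactants: 21 bromodiene lactone
Product: 22 C7 aldehyde of 21
Conditions: (COCl)2, DMSO, CH2Cl2, −78 → −40 °C; then Et3N, −78 → 0 °C
Reagents that add atoms: none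
Why: Swern oxidation of a primary triethylsilyl ether: the chlorosulfonium salt cleaves the unhindered primary silyl ether and oxidises it to the aldehyde in one operation, while the tertiary silyl ether on O4 is too hindered to react.

Step 15
Reactants: 22 bromo aldehyde
Product: 23 macrocyclic allylic alcohol (both C7 epimers)
Conditions: CrCl2 (10 equiv), NiCl2 (0.2 equiv), DMSO, rt, 2 mM, slow addition
Reagents that add atoms: none
Why: Intramolecular Nozaki–Hiyama–Kishi reaction: nickel inserts into the C8–Br bond, transmetalation gives the alkenylchromium species, and this adds to the aldehyde but not to the lactone; high dilution favours the 14-membered ring. C7 forms as a mixture that steps 16 and 17 converge.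

Step 16
Reactants: 23 macrocyclic allylic alcohol
Product: 24 macrocyclic enone
Conditions: Dess–Martin periodinane, NaHCO3, CH2Cl2, 0 °C
Reagents that add atoms: none
Why: Dess–Martin oxidation of a secondary allylic alcohol under buffered conditions; both C7 epimers give the same α-methylene ketone.

Step 17
Reactants: 24 macrocyclic enone
Product: 25 (7R)-macrocyclic allylic alcohol
Conditions: (S)-2-methyl-CBS-oxazaborolidine (0.5 equiv), catecholborane, toluene, −78 °C
Reagents that add atoms: none
Why: Corey–Bakshi–Shibata reduction: the (S)-oxazaborolidine binds the ketone with the branched alkenyl carbon C8 as the large group and the C6 methylene as the small one, and hydride delivery should give the 7R alcohol. Catecholborane at −78 °C reduces the carbonyl 1,2 and does not hydroborate the alkenes.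

Step 18
Reactants: 25 (7R)-macrocyclic allylic alcohol
Product: 26 (11S,12S)-epoxide (C4 triethylsilyl ether of the target)
Conditions: L-fructose-derived Shi ketone (0.5 equiv), KHSO5 (as Oxone), K2CO3, Bu4NHSO4, MeCN/CH2(OMe)2/aq. Na2B4O7 buffer, 0 °C
Reagents that add atoms: potassium peroxymonosulfate, [K+].[O-]S(=O)(=O)OO
Why: Shi epoxidation: the chiral dioxirane epoxidises E-trisubstituted alkenes through a spiro transition state, and this enantiomer of the ketone gives the (S,S)-epoxide, setting C11 and C12. The 1,1-disubstituted C8 methylene beside the carbinol is a poor substrate and should be left.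

Step 19
Reactants: 26 epoxide C4 triethylsilyl ether
Product: 27 CNP0262409.1
Conditions: HF·pyridine, pyridine, THF, 0 °C → rt
Reagents that add atoms: none
Why: Fluoride cleavage of the tertiary silyl ether; pyridine-buffered HF is mild enough to leave the trisubstituted epoxide, the allylic alcohol and the lactone intact.

## Compound list

1 | geraniol, (2E)-3,7-dimethylocta-2,6-dien-1-ol | CC(C)=CCC/C(C)=C/CO | starting material
2 | (2S,3S)-2,3-epoxygeraniol, [(2S,3S)-3-methyl-3-(4-methylpent-3-en-1-yl)oxiran-2-yl]methanol | OC[C@@H]1O[C@@]1(C)CCC=C(C)C | intermediate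
3 | Payne alkoxide, sodium (2S)-6-methyl-2-[(2R)-oxiran-2-yl]hept-5-en-2-olate | C1O[C@H]1[C@@](C)([O-])CCC=C(C)C.[Na+] | intermediate (not isolated)
4 | (2R,3S)-3,7-dimethyloct-6-ene-1,2,3-triol | OC[C@@H](O)[C@@](C)(O)CCC=C(C)C | intermediate
5 | primary tosylate, (2R,3S)-2,3-dihydroxy-3,7-dimethyloct-6-en-1-yl 4-methylbenzenesulfonate | Cc1ccc(cc1)S(=O)(=O)OC[C@@H](O)[C@@](C)(O)CCC=C(C)C | intermediate (not isolated)
6 | epoxy alcohol, (2S)-6-methyl-2-[(2R)-oxiran-2-yl]hept-5-en-2-ol | C1O[C@H]1[C@@](C)(O)CCC=C(C)C | intermediate
7 | triethyl{[(2S)-6-methyl-2-[(2R)-oxiran-2-yl]hept-5-en-2-yl]oxy}silane | C1O[C@H]1[C@@](C)(O[Si](CC)(CC)CC)CCC=C(C)C | intermediate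
8 | (4S)-4-[(2R)-oxiran-2-yl]-4-[(triethylsilyl)oxy]pentan-1-ol | C1O[C@H]1[C@@](C)(O[Si](CC)(CC)CC)CCCO | intermediate
9 | (2R)-2-{(2S)-2,5-bis[(triethylsilyl)oxy]pentan-2-yl}oxirane | C1O[C@H]1[C@@](C)(O[Si](CC)(CC)CC)CCCO[Si](CC)(CC)CC | intermediate
10 | penta-1,4-diene | C=CCC=C | starting material
11 | pentadienyllithium | [Li+].C=C[CH-]C=C | intermediate (not isolated)
12 | divinyl alcohol, (5R,6S)-3-ethenyl-6-methyl-6,9-bis[(triethylsilyl)oxy]non-1-en-5-ol (precursor of the key step) | C=CC(C=C)C[C@@H](O)[C@@](C)(O[Si](CC)(CC)CC)CCCO[Si](CC)(CC)CC | intermediate
13 | lactone 14 as a mixture of C15 epimers (C1, C3, C4 as in 14) | C=C[C@@H]1C[C@@H](OC(=O)C1C)[C@@](C)(O[Si](CC)(CC)CC)CCCO[Si](CC)(CC)CC | intermediate (not isolated)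
14 | vinyl lactone, (3S,4S,6R)-4-ethenyl-3-methyl-6-{(2S)-2,5-bis[(triethylsilyl)oxy]pentan-2-yl}oxan-2-one (product of the key step) | C=C[C@@H]1C[C@@H](OC(=O)[C@H]1C)[C@@](C)(O[Si](CC)(CC)CC)CCCO[Si](CC)(CC)CC | intermediate
15 | pent-3-yn-1-ol | CC#CCCO | starting material
16 | (3E)-4-iodopent-3-en-1-ol | OCC/C=C(\C)I | intermediate
17 | (3E)-4-iodopent-3-en-1-yl 4-methylbenzenesulfonate | Cc1ccc(cc1)S(=O)(=O)OCC/C=C(\C)I | intermediate
18 | (5E)-6-iodohept-5-en-1-yne | C#CCC/C=C(\C)I | intermediate
19 | (2E)-6-bromo-2-iodohepta-2,6-diene (C8–C12 arm, fragment 2) | C=C(Br)CC/C=C(\C)I | intermediate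
20 | B-alkyl-9-BBN adduct of 14 (boron on C13) | C(C[C@@H]1C[C@@H](OC(=O)[C@H]1C)[C@@](C)(O[Si](CC)(CC)CC)CCCO[Si](CC)(CC)CC)B1C2CCCC1CCC2 | intermediate (not isolated)
21 | bromodiene lactone, (3S,4R,6R)-4-[(3E)-7-bromo-3-methylocta-3,7-dien-1-yl]-3-methyl-6-{(2S)-2,5-bis[(triethylsilyl)oxy]pentan-2-yl}oxan-2-one | C=C(Br)CC/C=C(\C)CC[C@@H]1C[C@@H](OC(=O)[C@H]1C)[C@@](C)(O[Si](CC)(CC)CC)CCCO[Si](CC)(CC)CC | intermediate
22 | C7 aldehyde of 21 (CH2OSiEt3 at C7 replaced by CHO; O4 silyl ether kept) | C=C(Br)CC/C=C(\C)CC[C@@H]1C[C@@H](OC(=O)[C@H]1C)[C@@](C)(O[Si](CC)(CC)CC)CCC=O | intermediate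
23 | macrocyclic allylic alcohol, 14-membered ring with E-C11=C12, C8=C19, O4 silyl ether, both C7 epimers | C=C1CC/C=C(C)/CC[C@@H]2C[C@@H](OC(=O)[C@H]2C)[C@@](C)(O[Si](CC)(CC)CC)CCC1O | intermediate
24 | macrocyclic enone (C7 ketone of 23) | C=C1CC/C=C(C)/CC[C@@H]2C[C@@H](OC(=O)[C@H]2C)[C@@](C)(O[Si](CC)(CC)CC)CCC1=O | intermediate
25 | (7R)-macrocyclic allylic alcohol, O4 triethylsilyl ether | C=C1CC/C=C(C)/CC[C@@H]2C[C@@H](OC(=O)[C@H]2C)[C@@](C)(O[Si](CC)(CC)CC)CC[C@H]1O | intermediate
26 | (11S,12S)-epoxide, O4 triethylsilyl ether of the target | C=C1CC[C@@H]2O[C@@]2(C)CC[C@@H]2C[C@@H](OC(=O)[C@H]2C)[C@@](C)(O[Si](CC)(CC)CC)CC[C@H]1O | intermediate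
27 | CNP0262409.1 (1R,3R,4S,7R,11S,12S,15S) | C=C1CC[C@@H]2O[C@@]2(C)CC[C@@H]2C[C@@H](OC(=O)[C@H]2C)[C@@](C)(O)CC[C@H]1O | target

## Step count and least certain steps

Total: 19 steps; steps 9–12 make fragment 19. Longest linear sequence: 15 steps (steps 1–8 and 13–19).

**Step 8 (key step, the one step beyond known chemistry).**
- Most likely failure: β-hydride elimination of the C15 palladium alkyl toward C1 competes with CO insertion. This moves the double bond into conjugation with the second vinyl group and diverts the substrate into π-allyl palladium chemistry.
- Second failure mode: acyl capture may be faster than reversal of hydropalladation, so the two diastereotopic vinyl groups are carbonylated with little discrimination and the C1 epimer forms.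
- Fallback with known chemistry, from 12 back to 14: one vinyl group of 12 is hydroborated with 9-BBN-H (1 equiv) and oxidised with NaBO3 to the primary alcohol, giving (5R,6S)-3-ethenyl-6-methyl-6,9-bis[(triethylsilyl)oxy]nonane-1,5-diol F1 as both C1 epimers. TEMPO with PhI(OAc)2 oxidises the primary alcohol and closes the δ-lactone. The 1,3-cis lactone (4R,6R)-4-ethenyl-6-{(2S)-2,5-bis[(triethylsilyl)oxy]pentan-2-yl}oxan-2-one F2 is separated from its C1 epimer. Its enolate (LiN(iPr)2, −78 °C) is methylated with MeI anti to the vinyl group to give 14. This gives up group selection (C1 rests on a separation), but every operation is routine.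

**Step 7.**
- Most likely failure: loss of regiocontrol in the ambident pentadienyl anion, with attack through a terminal carbon giving the conjugated linear diene. Warming would also allow silyl migration from O4 to the new C3 alkoxide.
- Fallback, from 9 back to 12: the dianion of but-3-enoic acid (LiN(iPr)2, 2.2 equiv) opens 9 at C2 through its α-carbon. The hydroxy acid is closed with a carbodiimide to the α-vinyl lactone (5R)-3-ethenyl-5-{(2S)-2,5-bis[(triethylsilyl)oxy]pentan-2-yl}oxolan-2-one F3, whose C1 epimers do not matter. (i-Bu)2AlH at −78 °C gives the lactol (5R)-3-ethenyl-5-{(2S)-2,5-bis[(triethylsilyl)oxy]pentan-2-yl}oxolan-2-ol F4. Wittig methylenation with Ph3P=CH2 turns the lactol carbon into the second vinyl group and frees the C3 hydroxyl, giving 12.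

**Step 15.**
- Most likely failure: slow insertion of nickel into the 2-bromoalkene, so that at the dilution required the aldehyde is consumed by intermolecular coupling and oligomerisation.
- Fallback, from 14 and 18 back to 23: the borane 20 from 14 is coupled with the iodide of 18 under the conditions of step 13 to the enyne lactone F5 (C7 silyl ether, terminal C8≡C19 alkyne). Swern oxidation as in step 14 gives the ynal F6. A nickel-catalysed reductive ynal macrocyclisation (Ni(cod)2 as zerovalent nickel, a bulky N-heterocyclic carbene ligand, Et3SiH) joins C7 to the internal alkyne carbon and gives the macrocyclic C7 triethylsilyl ether F7. Mild acid methanolysis (pyridinium tosylate, MeOH, 0 °C) removes the secondary allylic silyl group but not the tertiary one and gives 23.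

**Step 17.**
- Most likely failure: poor facial selectivity, because the conformation of the 14-membered enone may present one carbonyl face regardless of the catalyst; some 1,4-reduction of the α-methylene ketone is also possible.
- Fallback, from 22 straight to 25: the ring closure of step 15 is run with a stoichiometric chiral sulfonamide ligand on chromium, so that C7 is set when C7–C8 forms and steps 16 and 17 are dropped. The ligand enantiomer is chosen for the 7R alcohol. No new compound is needed (F0).

**Step 18.**
- Most likely failure: the macrocycle's own preference for peripheral attack on one alkene face may oppose the catalyst; slow lactone hydrolysis at the basic pH is a lesser risk.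
- Fallback, from 21 back to 26: the epoxidation is moved to the open chain, where catalyst control of an E-trisubstituted alkene is most reliable. Shi epoxidation of 21 gives the (11S,12S)-epoxide of 21 F8. Swern oxidation gives the epoxy aldehyde F9. The chromium/nickel ring closure gives the epoxy macrocyclic alcohol F10 as C7 epimers. Dess–Martin oxidation gives the epoxy enone F11, and the reduction of step 17 gives 26.

## Further compounds

F1 | step 8 | (5R,6S)-3-ethenyl-6-methyl-6,9-bis[(triethylsilyl)oxy]nonane-1,5-diol, both C1 epimers (cembrane numbering) | OCCC(C=C)C[C@@H](O)[C@@](C)(O[Si](CC)(CC)CC)CCCO[Si](CC)(CC)CC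
F2 | step 8 | (4R,6R)-4-ethenyl-6-{(2S)-2,5-bis[(triethylsilyl)oxy]pentan-2-yl}oxan-2-one | C=C[C@@H]1C[C@@H](OC(=O)C1)[C@@](C)(O[Si](CC)(CC)CC)CCCO[Si](CC)(CC)CC
F3 | step 7 | (5R)-3-ethenyl-5-{(2S)-2,5-bis[(triethylsilyl)oxy]pentan-2-yl}oxolan-2-one, both C3 epimers | C=CC1C[C@@H](OC1=O)[C@@](C)(O[Si](CC)(CC)CC)CCCO[Si](CC)(CC)CC
F4 | step 7 | (5R)-3-ethenyl-5-{(2S)-2,5-bis[(triethylsilyl)oxy]pentan-2-yl}oxolan-2-ol, epimer mixture | C=CC1C[C@@H](OC1O)[C@@](C)(O[Si](CC)(CC)CC)CCCO[Si](CC)(CC)CC
F5 | step 15 | enyne lactone, (3S,4R,6R)-3-methyl-4-[(3E)-3-methyloct-3-en-7-yn-1-yl]-6-{(2S)-2,5-bis[(triethylsilyl)oxy]pentan-2-yl}oxan-2-one | C#CCC/C=C(\C)CC[C@@H]1C[C@@H](OC(=O)[C@H]1C)[C@@](C)(O[Si](CC)(CC)CC)CCCO[Si](CC)(CC)CC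
F6 | step 15 | ynal, C7 aldehyde of F5 | C#CCC/C=C(\C)CC[C@@H]1C[C@@H](OC(=O)[C@H]1C)[C@@](C)(O[Si](CC)(CC)CC)CCC=O
F7 | step 15 | C7 triethylsilyl ether of 23, both C7 epimers | C=C1CC/C=C(C)/CC[C@@H]2C[C@@H](OC(=O)[C@H]2C)[C@@](C)(O[Si](CC)(CC)CC)CCC1O[Si](CC)(CC)CC
F0 | step 17 | none | none
F8 | step 18 | (11S,12S)-epoxide of 21 | C=C(Br)CC[C@@H]1O[C@@]1(C)CC[C@@H]2C[C@@H](OC(=O)[C@H]2C)[C@@](C)(O[Si](CC)(CC)CC)CCCO[Si](CC)(CC)CC
F9 | step 18 | epoxy aldehyde, C7 aldehyde of F8 | C=C(Br)CC[C@@H]1O[C@@]1(C)CC[C@@H]2C[C@@H](OC(=O)[C@H]2C)[C@@](C)(O[Si](CC)(CC)CC)CCC=O
F10 | step 18 | epoxy macrocyclic allylic alcohol, both C7 epimers | C=C1CC[C@@H]2O[C@@]2(C)CC[C@@H]2C[C@@H](OC(=O)[C@H]2C)[C@@](C)(O[Si](CC)(CC)CC)CCC1O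
F11 | step 18 | epoxy macrocyclic enone | C=C1CC[C@@H]2O[C@@]2(C)CC[C@@H]2C[C@@H](OC(=O)[C@H]2C)[C@@](C)(O[Si](CC)(CC)CC)CCC1=O
A1 | alternative 1 | seco keto aldehyde (C3 aldehyde, C4 methyl ketone, C16 triethylsilyl ether, C7 tert-butyldimethylsilyl ether) | O=CC[C@H]([C@H](C)CO[Si](CC)(CC)CC)CC/C(C)=C/CCC(=C)[C@H](O[Si](C)(C)C(C)(C)C)CCC(C)=O
A2 | alternative 1 | macrocyclic 3,4-diol | C=C1CC/C=C(C)/CC[C@@H]([C@H](C)CO[Si](CC)(CC)CC)C[C@@H](O)[C@@](C)(O)CC[C@H]1O[Si](C)(C)C(C)(C)C
A3 | alternative 2 | macrocyclic diene acid (E-C3=C4, E-C11=C12, C7 triethylsilyl ether) | C=C1CC/C=C(C)/CC[C@@H]([C@H](C)C(=O)O)C/C=C(C)/CC[C@H]1O[Si](CC)(CC)CC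
A4 | alternative 2 | C7 triethylsilyl ether of the target | C=C1CC[C@@H]2O[C@@]2(C)CC[C@@H]2C[C@@H](OC(=O)[C@H]2C)[C@@](C)(O)CC[C@H]1O[Si](CC)(CC)CC
A5 | alternative 3 | open-chain lactone with C10 allylic phenyl sulfone and C9 allylic bromide | O=S(=O)(c1ccccc1)C/C=C(C)/CC[C@@H]2C[C@@H](OC(=O)[C@H]2C)[C@@](C)(O[Si](CC)(CC)CC)CC[C@@H](O[Si](C)(C)C(C)(C)C)C(=C)CBr
A6 | alternative 3 | macrocyclic C10 sulfone, C10 epimers | C=C1CC(S(=O)(=O)c2ccccc2)/C=C(C)/CC[C@@H]2C[C@@H](OC(=O)[C@H]2C)[C@@](C)(O[Si](CC)(CC)CC)CC[C@H]1O[Si](C)(C)C(C)(C)C
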